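The readings stem from a simulated flask for an exercise; scatter was added.

What share of the electrophile has reacted after 80 min of dosing in epsilon and in zeta, and does the free base change it?

| flask | electrophile | nucleophile | free base | remark | time |
|---|---|---|---|---|---|
| cedar | 0.10 M (fed, over 80 min) | 0.080 M | 0.13 M | run made earlier; the fed solution adds 0.20 times the starting volume |  |
| maple | 0.10 M (fed, over 80 min) | 0.080 M | 0.28 M | run made earlier; the fed solution adds 0.20 times the starting volume |  |
| epsilon | 0.10 M (fed, over 80 min) | 0.0800 M | 0.110 M | the fed solution adds 0.20 times the starting volume | 80 min |
| zeta | 0.10 M (fed, over 80 min) | 0.0800 M | 0.220 M | the fed solution adds 0.20 times the starting volume | 80 min |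

- cedar (time / min: electrophile / %, target / %): 6.00: 9.6, 0.3; 12.0: 12.9, 1.7; 20.0: 20.4, 5.4; 25.0: 24.5, 7.5; 30.0: 25.8, 9.7; 40.0: 34.5, 16.6
- maple (time / min: electrophile / %, target / %): 6.00: 7.0, 1.2; 12.0: 12.2, 1.8; 20.0: 20.9, 5.1; 25.0: 22.2, 7.4; 30.0: 26.7, 9.9; 40.0: 33.2, 16.5

(standard deviation of a reading: 1 percentage point)

* part of the electrophile that has reacted at the end, epsilon
* part of the electrophile that has reacted at the end, zeta
* what raising the concentration of free base from its lowest to its highest value here does to the part of the electrophile that has reacted (changes below 5 percentage points count as none) (it falls / no change / it rises)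

I started from the readings at 40.0 min: target stood at 16.6% in cedar and 16.5% in maple, nearly the same, with free base at 0.13 M against 0.28 M. So I wrote no free base into the rate. I assumed that each target sets free one acid and that this acid takes a second nucleophile, a toll of two nucleophile per target. On that assumption nucleophile is the limiting reagent, and my reckoning has a ceiling on the reacted part, C = 40.0%, the nucleophile charge over the toll times the electrophile charge.

Next I took the rate as k·A·N/V, with A and N the amounts of electrophile and free nucleophile and V the volume. With the toll, ln N falls at twice k·A/V, which integrates in closed form: the reacted part is X = C(1 − e^−θ), where θ is the toll times k times the time integral of A/V. I needed no k, since the mean target reading 16.6%, taken as the reacted part, gives θ = 0.534 at 40.0 min. Taking A as a steady share of what had entered and V as constant, θ grows with the square of time, so at 80 min it is 2.14 and X is 35.3%.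

The weak link was the constant volume. With V growing, the integral goes as u − ln(1 + u), where u is the volume gained over the starting volume. The end-to-40.0 min ratio is then 3.77, so θ is 2.01 and X is 34.7%. I committed to that for both flasks, though epsilon's 0.110 M lies below the tested base.

The forecast stood at 40.5% and 41%, with no change, holding that “the rate stays near 0.006 per min as electrophile build-up offsets nucleophile depletion and dilution”. Its epsilon figure is 5.8 percentage points above my reckoned one.

After 80 min, epsilon gave 33.4% and zeta 33.7%, a shift of 0.29 points, so the answer is no change. In epsilon 22% of the nucleophile's charge stayed free against 67% of the electrophile's charge; free nucleophile is the reading to watch on a repeat. Counted in epsilon, the toll came to 1.86 nucleophile per reacted electrophile, and the flask stood at 83.5% of C.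

    electrophile + nucleophile → acid set free + target (k = 0.00570 L mol⁻¹ s⁻¹)
    nucleophile + acid set free ⇌ protonated nucleophile, settled at all times (K = 700 L mol⁻¹)
    acid set free + free base ⇌ salt of the base (K = 150 L mol⁻¹, k = 0.00700 L mol⁻¹ s⁻¹)
    target ⇌ isomer of the product (K = 0.230, k = 4.50 × 10⁻⁵ s⁻¹)
    free base ⇌ dormant form (K = 0.480, k = 1.00 × 10⁻⁴ s⁻¹)

For the flask like zeta but with 0.17 M of electrophile, C drops to 23.5%, θ grows with the charge to 3.42 at the same share, and X comes to 22.8%. That flask gave 24.8%, 1.3 points past the C reckoned for it.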